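If left-handed and right-handed substrate stayed equal throughout, the product's excess could be read from one ratio, and any shortfall of left-handed substrate would be a small correction to it.

| setting | cedar | maple | flask |
|---|---|---|---|
| left-handed substrate | 0.80 M | 0.80 M | 0.80 M |
| right-handed substrate | 0.80 M | 0.80 M | 0.80 M |
| partner | 2.5 equiv | 1.2 equiv | 2.50 equiv |
| racemization catalyst | 2.5 mol% | 2.5 mol% | 2.5 mol% |
| remark | the very flask that is asked about, followed so far | run made earlier |  |
| time |  |  | 10 h |

cedar run (percent of the left-handed substrate and right-handed substrate together charged)

| time / min | left-handed product / % | right-handed product / % | left-handed substrate / % |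
|---|---|---|---|
| 4.00 | 0 | 0 | 49.4 |
| 12.0 | 0.7 | 0 | 51.2 |
| 20.0 | 3.0 | 0 | 49.1 |
| 30.0 | 3.3 | 0.7 | 46.8 |
| 40.0 | 6.4 | 0.8 | 45.4 |
| 60.0 | 6.2 | 1.7 | 45.0 |
| 80.0 | 8.8 | 2.2 | 45.2 |

maple run (percent of the left-handed substrate and right-handed substrate together charged)

| time / h | left-handed product / % | right-handed product / % | left-handed substrate / % |
|---|---|---|---|
| 1.00 | 2.8 | 1.9 | 46.6 |
| 2.00 | 6.6 | 2.3 | 45.0 |
| 3.00 | 7.6 | 1.7 | 44.5 |
| 4.00 | 9.2 | 1.8 | 42.8 |
| 5.00 | 10.3 | 2.9 | 41.0 |
| 6.00 | 13.3 | 3.5 | 43.1 |
| 8.00 | 11.9 | 4.3 | 38.2 |

(each reading ± 1 percentage point)

1. left-handed product and right-handed product together, in percent of the left-handed substrate and right-handed substrate charged together, at 10 h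
2. excess of left-handed product over right-handed product in the product at 10 h
3. whether the exchange between left-handed substrate and right-handed substrate keeps pace with the reaction: how far the product's excess at 10 h gets from its value without exchange to its value with instant exchange (above 80 % keeps pace, below 20 % hardly takes part, else lags behind)

Summing the product readings, I got a left-to-right ratio of 5.26 in cedar, the flask asked about, and 3.35 in maple. Their geometric mean, 4.20, was my reading of the selectivity factor, the rate of left-handed product over right-handed product at equal substrate.

Instant exchange keeps the substrates equal, so my ceiling for cedar's excess was 61.5 %. For the floor I needed a conversion. Maple's two products summed to 13.2 % at 5.00 h and 16.2 % at 8.00 h, so its readings were still climbing and gave me no plateau to read. As a rough working figure, not a bound, I scaled that last reading by the partner charge, which gave about 33.8 % for cedar. Without exchange, that conversion leaves the substrate ratio near 0.523 at the end. Taking the midpoint between this and unity as the average correction to the selectivity factor put the floor near 52.3 %.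

The forecast gave 31 % and an excess of 57 %, inside my bracket, on the ground “Exchange therefore helps but lags”. Its yield stood below my 33.8 %.

    partner + left-handed substrate → left-handed product (k = 0.0690 /M/h)
    partner + right-handed substrate → right-handed product (k = 0.0160 /M/h)
    left-handed substrate + racemization catalyst ⇌ right-handed substrate + racemization catalyst, rate k3*[racemization catalyst]*[left-handed substrate] forward; the back reaction follows from the equilibrium constant (k = 14.0 /M/h)
    2 partner → self-condensation product (k = 0.0550 /M/h)
    2 racemization catalyst ⇌ resting dimer, settled at all times (K = 29.0 /M)
    partner → decomposition product (k = 4.50 × 10⁻⁴ /h)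

Cedar gave 30.8 % and an excess of 59.1 %, and the verdict on the exchange was lags behind, 55 % of the way between the two limiting excesses. Partner stood at 22 % of its charge, and just after the start its loss to self-condensation product ran 4.0 times its use on left-handed product. Divided by my selectivity factor, the final product ratio of 3.89 implies an average left-to-right substrate ratio of 0.926. In a neighbour flask charged with 0.620 equiv of partner, which reached 12.1 %, the same ceiling of 61.5 % stood over an excess of 61.3 %.

Readings and results are simulated with made-up constants; scatter was added.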